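# Total synthesis of Dichrostachine E

**Retrosynthetic overview**
1. Dichrostachine E comes from global debenzylation and tert-butyl ester cleavage of the protected skeleton **16**.
2. The cyclohexene ring, the quaternary Ca–C12 bond and the cis ring fusion come from a Lewis-acid 6-endo cation–olefin (Mukaiyama–Michael/ene-type) cyclization of chromonyl-quinone **15** onto its tethered E-trisubstituted alkene. The quinone is the methoxy-enedione ring.
3. Quinone **15** comes from CAN oxidative demethylation of flavone **14**. The C15–aryl bond of **14** is made by B-alkyl Suzuki coupling of the terminal-vinyl hydroboration product **8** (from a communic-type diene) with bromoflavone **13**.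
4. Bromoflavone **13** is built from 2,4,5-trimethoxybenzaldehyde (Comins bromination, Claisen–Schmidt, I2/DMSO). The C7 β-OH is installed on the communic-type acid with the diene masked as a sulfolene.
5. Order of construction: decalin (from the starting acid), then chromone, then quinone (ring 2), then cyclohexene ring 1 (last C–C bond), then deprotection.

**Assumptions**
- 4-epi-trans-Communic acid (equatorial CO2H at C4, matching the target's C4) is taken as catalogue natural-product supply.
- Only substrates and products are numbered. Reagents that leave atoms in a product are named with SMILES in each step.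

---

**Step 1**
Reactants: **1** 4-epi-trans-communic acid
Product: **2** tert-butyl ester of 1
Conditions: tBuOC(=NiPr)NHiPr (3 equiv), CH2Cl2, 40 °C, 24 h
Reagents that add atoms: O-tert-butyl-N,N'-diisopropylisourea, CC(C)N=C(OC(C)(C)C)NC(C)C
Why: Isourea-mediated tert-butylation of the hindered α-quaternary acid, which avoids strong acid and gives an ester removable by BCl3 at the end; no stereocentre is touched.

**Step 2**
Reactants: **2**
Product: **3** 3-sulfolene (SO2 adduct across C12/C15) of 2, as a C12 epimer mixture
Conditions: liquid SO2 (sealed tube), BHT (cat.), 25 °C, 60 h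
Reagents that add atoms: sulfur dioxide, O=S=O
Why: Cheletropic SO2 addition to the 1,3-diene masks it so that the next allylic oxidation is selective for the C8(17) methylene; the new C12 stereocentre is erased in step 5.

**Step 3**
Reactants: **3**
Product: **4** 7-oxo-8(17)-ene sulfolene (exocyclic enone)
Conditions: CrO3 (8 equiv), 3,5-dimethylpyrazole (8 equiv), CH2Cl2, –20 °C, 6 h
Reagents that add atoms: chromium trioxide (source of the C=O oxygen), O=[Cr](=O)=O
Why: Salmond allylic oxidation of the ring C7–H2 next to the exocyclic methylene; the sulfolene alkene is electron-poor and survives.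

**Step 4**
Reactants: **4**
Product: **5** 7β-hydroxy sulfolene
Conditions: NaBH4, CeCl3·7H2O, MeOH/CH2Cl2 1:1, –78 → 0 °C
Reagents that add atoms: none
Why: Luche 1,2-reduction; axial hydride delivery from the α-face (flanked only by 5α-H and 9α-H) gives the equatorial 7β-OH, the configuration of the target, with the minor 7α epimer separable.

**Step 5**
Reactants: **5**
Product: **6** tert-butyl 7β-hydroxy-4-epi-communate (12E-diene regenerated)
Conditions: toluene (0.01 M), BHT, 110 °C, N2 sparge, 3 h
Reagents that add atoms: none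
Why: Retro-cheletropic SO2 extrusion is stereospecific and disrotatory, so the C12 substituent rotates outward and gives the 12E-diene; the C12 stereocentre of **3** is lost.

**Step 6**
Reactants: **6**
Product: **7** 7β-benzyl ether
Conditions: NaH (2 equiv), BnBr (1.5 equiv), TBAI (0.1 equiv), THF, 0 °C → 25 °C
Reagents that add atoms: benzyl bromide, BrCc1ccccc1
Why: Williamson etherification (no sulfone is present any more, so NaH is safe), giving a protecting group that matches the phenols and is removed in the last step; C7 is retained.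

**Step 7**
Reactants: **7**
Product: **8** C15 B-alkyl-9-BBN (not isolated)
Conditions: 9-BBN dimer (0.55 equiv), THF, 0 °C → 25 °C, 4 h; used in situ
Reagents that add atoms: 9-BBN, [BH]1C2CCCC1CCC2
Why: Hydroboration with a bulky dialkylborane occurs at the monosubstituted terminal C14=C15 alkene and not at the hindered exocyclic methylene or the trisubstituted C12=C13 alkene, which keeps the 12E geometry.

**Step 8**
Reactants: **9** 2,4,5-trimethoxybenzaldehyde
Product: **10** 6-bromo-2,4,5-trimethoxybenzaldehyde
Conditions: (i) LiN(Me)CH2CH2NMe2 (1.1 equiv), THF, 0 °C; (ii) s-BuLi (3 equiv), –20 °C, 3 h; (iii) BrCF2CF2Br (3 equiv), –78 °C → 25 °C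
Reagents that add atoms: 1,2-dibromotetrafluoroethane, BrC(F)(F)C(F)(F)Br
Why: Comins in-situ α-amino-alkoxide-directed ortho-lithiation occurs at C6, the only free position ortho to the masked aldehyde; C3, between two OMe groups, is the competing site.

**Step 9**
Reactants: **10**; **11** 2'-hydroxy-4',6'-bis(benzyloxy)acetophenone
Product: **12** (E)-2'-hydroxychalcone
Conditions: KOH (50% aq.), EtOH, 25 °C, 48 h
Reagents that add atoms: none
Why: Claisen–Schmidt aldol condensation; the benzyl ethers survive and only the E-enone forms.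

**Step 10**
Reactants: **12**
Product: **13** 5,7-bis(benzyloxy)-2-(6-bromo-2,4,5-trimethoxyphenyl)chromone
Conditions: I2 (0.2 equiv), DMSO, 130 °C, 1 h
Reagents that add atoms: none
Why: I2/DMSO oxidative cyclization (oxa-Michael then dehydrogenation) of the 2'-hydroxychalcone gives the flavone; no stereocentre is involved.

**Step 11**
Reactants: **8** (1.3 equiv); **13**
Product: **14** flavone carrying the labdane chain at C6' of the B ring
Conditions: Pd(dppf)Cl2 (10 mol%), K3PO4 (3 equiv), THF/H2O 10:1, 65 °C, 12 h
Reagents that add atoms: none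
Why: B-alkyl Suzuki–Miyaura coupling forms the C15–aryl bond; the E-alkene and all labdane stereocentres are untouched.

**Step 12**
Reactants: **14**
Product: **15** 2-methoxy-5-(chromon-2-yl)-6-alkyl-1,4-benzoquinone
Conditions: CAN (2.5 equiv), MeCN/H2O 4:1, 0 °C, 10 min
Reagents that add atoms: water, O (source of the quinone oxygens)
Why: CAN oxidative demethylation of the only para-dimethoxy pair (C2'/C5') gives the quinone and leaves the C4' OMe as the vinylogous-ester methoxy of ring 2.

**Step 13**
Reactants: **15**
Product: **16** protected Dichrostachine E (tert-butyl ester, tri-O-benzyl)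
Conditions: Me2AlCl (3 equiv), CH2Cl2, –78 → –20 °C, 4 h; Rochelle salt work-up
Reagents that add atoms: none (isomerization)
Why: Proposed new method: Me2AlCl binds the C1 carbonyl and makes C5 (Ca, the β-carbon bearing the chromone) electrophilic; the nucleophilic C12 of the E-trisubstituted alkene attacks it in a chair-like 6-endo closure, which builds the quaternary Ca–C12 bond and a tertiary cation at C13. Loss of H+ from C14 gives the endocyclic C13=C14 alkene, and protonation of the aluminium enolate at Cb gives the cis ring fusion. The closest known chemistry is Snider's Me2AlCl-promoted alkene–enone ene/Michael cyclizations and polyene cyclizations terminated on enones. Facial control relative to the remote C9 is expected to be modest, so the two diastereomers are separated by HPLC.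

**Step 14**
Reactants: **16**
Product: **17** Dichrostachine E
Conditions: BCl3 (1 M in CH2Cl2, 10 equiv), pentamethylbenzene (8 equiv), CH2Cl2, –78 °C, 1 h; MeOH quench
Reagents that add atoms: none
Why: BCl3 with a cation scavenger cleaves the two aryl benzyl ethers, the C7 benzyl ether and the tert-butyl ester at –78 °C without hydrogenation, leaving the alkenes, the enol methyl ether and all stereocentres intact.

---

**Compound list**
1 | 4-epi-trans-communic acid | C=C1CC[C@@H]2[C@](C)(CCC[C@@]2(C)C(=O)O)[C@H]1C/C=C(\C)C=C | starting material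
2 | tert-butyl ester of 1 | C=C1CC[C@@H]2[C@](C)(CCC[C@@]2(C)C(=O)OC(C)(C)C)[C@H]1C/C=C(\C)C=C | intermediate
3 | 3-sulfolene (SO2 adduct) of 2, C12 epimers | C=C1CC[C@@H]2[C@](C)(CCC[C@@]2(C)C(=O)OC(C)(C)C)[C@H]1CC1C(C)=CCS1(=O)=O | intermediate
4 | 7-oxo sulfolene | C=C1C(=O)C[C@@H]2[C@](C)(CCC[C@@]2(C)C(=O)OC(C)(C)C)[C@H]1CC1C(C)=CCS1(=O)=O | intermediate
5 | 7β-hydroxy sulfolene | C=C1[C@@H](O)C[C@@H]2[C@](C)(CCC[C@@]2(C)C(=O)OC(C)(C)C)[C@H]1CC1C(C)=CCS1(=O)=O | intermediate
6 | tert-butyl 7β-hydroxy-4-epi-communate | C=C1[C@@H](O)C[C@@H]2[C@](C)(CCC[C@@]2(C)C(=O)OC(C)(C)C)[C@H]1C/C=C(\C)C=C | intermediate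
7 | 7β-benzyloxy diene | C=C1[C@@H](OCc3ccccc3)C[C@@H]2[C@](C)(CCC[C@@]2(C)C(=O)OC(C)(C)C)[C@H]1C/C=C(\C)C=C | intermediate
8 | C15 B-alkyl-9-BBN | C=C1[C@@H](OCc3ccccc3)C[C@@H]2[C@](C)(CCC[C@@]2(C)C(=O)OC(C)(C)C)[C@H]1C/C=C(\C)CCB4C5CCCC4CCC5 | intermediate
9 | 2,4,5-trimethoxybenzaldehyde | COc1cc(OC)c(C=O)cc1OC | starting material
10 | 6-bromo-2,4,5-trimethoxybenzaldehyde | COc1cc(OC)c(C=O)c(Br)c1OC | intermediate
11 | 2'-hydroxy-4',6'-bis(benzyloxy)acetophenone | CC(=O)c1c(O)cc(OCc2ccccc2)cc1OCc1ccccc1 | starting material
12 | 2'-hydroxychalcone | COc1cc(OC)c(/C=C/C(=O)c2c(O)cc(OCc3ccccc3)cc2OCc2ccccc2)c(Br)c1OC | intermediate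
13 | 6'-bromoflavone | COc1cc(OC)c(-c2cc(=O)c3c(OCc4ccccc4)cc(OCc4ccccc4)cc3o2)c(Br)c1OC | intermediate
14 | coupled flavone | C=C1[C@@H](OCc3ccccc3)C[C@@H]2[C@](C)(CCC[C@@]2(C)C(=O)OC(C)(C)C)[C@H]1C/C=C(\C)CCc4c(OC)c(OC)cc(OC)c4-c5cc(=O)c6c(OCc7ccccc7)cc(OCc7ccccc7)cc6o5 | intermediate
15 | chromonyl quinone | C=C1[C@@H](OCc3ccccc3)C[C@@H]2[C@](C)(CCC[C@@]2(C)C(=O)OC(C)(C)C)[C@H]1C/C=C(\C)CCC4=C(c5cc(=O)c6c(OCc7ccccc7)cc(OCc7ccccc7)cc6o5)C(=O)C=C(OC)C4=O | intermediate
16 | protected Dichrostachine E | C=C1[C@@H](OCc3ccccc3)C[C@@H]2[C@](C)(CCC[C@@]2(C)C(=O)OC(C)(C)C)[C@H]1C[C@@H]1C(C)=CC[C@H]2C(=O)C(OC)=CC(=O)[C@@]12c1cc(=O)c2c(OCc3ccccc3)cc(OCc3ccccc3)cc2o1 | intermediate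
17 | Dichrostachine E | C=C1[C@@H](O)C[C@@H]2[C@](C)(CCC[C@@]2(C)C(=O)O)[C@H]1C[C@@H]1C(C)=CC[C@H]2C(=O)C(OC)=CC(=O)[C@@]12c1cc(=O)c2c(O)cc(O)cc2o1 | target

**Total steps:** 14. **Longest linear sequence:** 11 steps (1 → 2 → 3 → 4 → 5 → 6 → 7 → 8 → 14 → 15 → 16 → 17).

**Three steps most likely to fail**
1. **Step 13 (Me2AlCl cyclization):** the C5 (Ca) regiochemistry, oxygen trapping of the C13 cation, and the diastereoselectivity at C12/Ca/Cb are all uncertain.
2. **Step 12 (CAN oxidation):** the acidic oxidant may cleave the tert-butyl ester or attack the alkenes. Fallback: oxidize the chain-free des-bromo flavone to the quinone first and install the C15 chain by Ag/persulfate radical C–H alkylation of the quinone with the corresponding alkyl-BF3K, which changes how the b–C15 bond is made.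
3. **Step 14 (BCl3 global deprotection):** HCl or BCl3 could hydrochlorinate the methylene or demethylate the vinylogous-ester OMe. Fallback: redesign the protection strategy with fluoride-labile groups (TBS on C7-OH and phenols, 2-(trimethylsilyl)ethyl ester) and remove all of them with buffered TBAF/AcOH.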